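**Remark on the chemistry.** The target has no stereocentre (every sp3 carbon is a CH2, a CH3 or a carbon bearing two methyl groups), so no configuration has to be set and the SMILES carry no stereodescriptors. 7-Hydroxycoumarin is taken as the commercial entry to ring A because it already holds the three-carbon chain and a masked C2' oxygen. No error was found in the precursor or product structures of the key step; both are used unchanged as compounds 10 and 13.

## Structural features

Kazinol D is an achiral 1,3-diarylpropane in which a CH2CH2CH2 chain joins C1' of ring A to C6 of ring B. Ring A is a resorcinol (free hydroxyls at C2' and C4') whose C5' carries a 2-methylbut-3-en-2-yl (1,1-dimethylallyl) group, a quaternary benzylic carbon ortho to the C4' hydroxyl. Ring B is the benzo ring of a 2,2-dimethylchroman (O1, C2 with two methyls, C3, C4, C4a, C8a) and is substituted everywhere except C7: prenyl on C5, the propane chain on C6, a free hydroxyl on C8. Since there is no stereocentre, no stereocentres stand next to each other, and the whole problem is regiochemistry on two crowded, electron-rich arenes. The fragile groups are the 1,1-dimethylallyl group beside a free phenol (acid closes it to a dihydrobenzofuran, heat can isomerise it), the prenyl group (acid, double-bond migration) and the catechol-type oxygens of ring B (oxidation). The three C=C bonds also rule out hydrogenation or hydroboration once they are in place. The real difficulty is the pentasubstituted ring B with its hindered tertiary alkyl aryl ether, and the sp3–sp2 union of the two halves without any reduction step. The key step exploits the fact that C4 is an unsubstituted CH2 on C4a, ortho to the oxygen-bearing C8a: this is the footprint of a phenol-derived ortho-quinone methide (C4 as exocyclic methylene, C8a as carbonyl) that has taken up 2-methylpropene as C3, C2 and both methyl groups.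

## Logic of the disconnections

**26 to 25.** The three O–CH2 acetal bonds on the C2', C4' and C8 oxygens are cut. All phenols must be masked during the methide and organometallic chemistry, and one kind of group allows a single final operation. The skeleton is not simplified, but the forward step must be mild enough for the dimethylallyl phenol and the prenyl group.

**25 to 15 and 23 (through 24).** The bond between C6 of ring B and the first CH2 of the chain is cut. This divides the molecule into two halves of similar size, each with one sensitive alkene, and the sp3–sp2 bond can be made from an alkylzinc reagent that tolerates alkenes and acetals, so no reduction is needed. The forward step demands oxidative addition at a hindered, electron-rich aryl bromide and transmetalation faster than β-hydride elimination, and zinc insertion into 23 that leaves its vinyl group alone.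

**15 to 13 and 14.** The C=C bond of the prenyl group is cut by retro-cross-metathesis. A prenyl alkene next to the methide carbon would intercept the methide of the key step, so the side chain is carried as allyl until the chroman exists. The forward metathesis must be run before the coupling, while the molecule holds only one terminal alkene and before a palladium hydride could isomerise an allyl group.

**13 to 10 and 11 (through 12).** C4–C3 and O1–C2 are cut in a retro hetero-Diels–Alder sense. One move removes the heterocycle, the tertiary ether and four carbons, leaving a salicyl alcohol and a gaseous alkene. The forward step demands exactly one CH2OH ortho to a free phenol, a masked C8 oxygen, a side chain that cannot trap the methide, and a large excess of 11.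

**10 to 9 to 8.** The bond from the ring carbon that becomes C4a to the carbon that becomes C4 is cut (reduction of an aldehyde that comes from ortho-formylation). In 8 the only free position ortho to the phenol is the one required, so the regiochemistry is forced. The formylation must tolerate the acetal, the aryl bromide, the allyl group and the crowding by the allyl neighbour.

**8 to 6 (through 7), then 5 and 4.** The CH2–CH bond of the allyl group is cut to a benzylic bromide and a vinylmagnesium reagent; the bromide goes back to the alcohol and the aldehyde. The formyl carbon of the starting arene thus becomes the benzylic carbon of the C5 side chain, and copper catalysis leaves the aryl bromide alone. The price is that the phenol must be silylated for these steps and freed again.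

**4 to 3 to 2 to 1.** The O–Si bond and the O–CH2 acetal bond are cut, and the methyl ether of 1 is traded for the acetal. In 2 the hydroxyl para to the formyl group is much the more acidic, so it takes the acetal and becomes the C8 oxygen, while the other oxygen stays free to become O1. The forward step demands clean mono-alkylation.

**23 to 22 to 21 to 20.** The C–I bond goes back to C–OH, the two acetals to free phenols, and the primary alcohol and the C2' phenol to the lactone of 20. The lactone keeps the chain at the acid level and masks the C2' oxygen until the quaternary carbon is in place. The forward steps demand protection of the phenols in the presence of the primary alcohol and the absence of acid.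

**20 to 18 (through 19), then 17 and 16.** The bond from the aryl carbon to the carbon bearing two methyls is cut by a retro-[3,3] shift to the O-prenyl ether; the ether goes back to the phenol 17, and 17 to 16 by removal of two hydrogens. A sigmatropic shift of a prenyl ether is the most direct way to an ortho-1,1-dimethylallyl phenol, and the hydrogenation is placed before any other alkene exists. The forward step demands migration to C6 and not to C8, and trapping of the new phenol before it rearranges further.

## Other disconnections considered

**Alternative 1:** The product of the key step would be A1, the target with acetals on the C2' and C8 oxygens and a free C4' phenol. The cut is made at the quaternary carbon of ring A: its C–CH3 and C–vinyl bonds are removed, leading back to the aryl methyl ketone A2, whose C4' oxygen carries a tert-butyl carbonate.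

- Forward step: MeMgBr would add to the ketone of A2, the tertiary alkoxide would take over the carbonate, loss of tert-butyl carbonate would give the ring A methide A3, and CH2=CHMgBr would add to its exocyclic carbon. No ring is closed.
- In its favour: the position of the quaternary carbon is fixed by the position of the acetyl group, so the ortho/ortho' question of step 13 does not arise; on this point the alternative is the better plan. The cascade runs at low temperature and frees the C4' phenol.
- Against it here: it does not touch the problem of ring B, whose chroman and pentasubstituted arene would still have to be made by something like step 9. A3 carries two methyl groups and can collapse by 1,5-hydrogen shift to an isopropenylphenol before the less reactive vinyl reagent adds. Two different Grignard reagents must be staged in one flask, and the cascade would run on the fully assembled skeleton.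
- Comparison: both plans use an ortho-quinone methide, the alternative as a Michael acceptor on ring A and the chosen plan as a heterodiene on ring B. Acetylation, carbonate formation and cascade cost about as much as steps 12 and 13, so the alternative is equal in step economy and better in regiocontrol on ring A. It is weaker in that it builds no ring and places its riskiest step last.

**Alternative 2:** The product of the key step would be A4, the target with silyl ethers on ring A and a 2-(trimethylsilyl)ethyl ether on the C8 oxygen. The cut goes through the benzene ring of ring B: C8a–C4a and C6–C5 are removed, so that C8a, C8, C7 and C6 come from a pyridazine and C4a and C5 from an alkyne tethered through O1, C2, C3 and C4. The precursor is A5.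

- Forward step: the alkyne of A5 would add across pyridazine C3 and C6 in an intramolecular inverse-demand (4+2) cycloaddition and N2 would be lost, closing the benzene ring and the dihydropyran ring in one thermal operation.
- In its favour: all five substituents of ring B are placed by construction, with no aromatic substitution whose regiochemistry could fail. Two rings and two C–C bonds are made at once, against one ring, one C–C and one C–O bond in step 9; on bond count the alternative is the better plan. Like step 9 it raises no stereochemical question (equal), and loss of N2 makes it irreversible.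
- Against it here: the pyridazine of A5 carries two alkoxy groups that raise its LUMO, so an unactivated alkyne should need temperatures well above those of step 9. At such temperatures the tertiary alkyl heteroaryl ether can fragment by elimination, and the skipped enyne can isomerise. The tertiary ether that step 9 makes directly must here be made beforehand by substitution with a hindered tertiary alkoxide, and the three silicon groups need two kinds of deprotection.
- Comparison: both key steps are thermal cycloadditions driven by aromatisation (equal). The alternative is more convergent, since ring A and the chain are already attached and no cross-coupling is needed (better). The synthesis of the trisubstituted pyridazine and the tertiary propargylic tether is expected to cost more than steps 1 to 8, and the risk sits in a late step on a fully elaborated substrate.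

**Alternative 3:** The product of the key step would be the racemic flavan A6. The cut is Cα–Cβ of the three-carbon chain together with a temporary O–Cγ bond; the partners are the ring A salicyl alcohol A7 and the ring B styrene A9.

- Forward step: A7 would lose water on heating to give the methide A8, which adds across the vinyl group of A9 (Cα to Cβ, oxygen to the benzylic Cγ). The benzylic C–O bond of A6 must then be cleaved reductively to give the phenol A10 before the acetals are removed.
- In its favour: it uses the same methide logic as step 9 but with a styrene, which is a better 2π partner than 11 because the aryl group stabilises the developing positive charge; here the alternative is the better reaction. It forms the chain C–C bond without an organozinc reagent or palladium, and ring A needs no three-carbon chain, so that fragment is shorter (better).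
- Against it here: it creates a stereocentre at the flavan C2 that the target does not have and that is destroyed again. The ring opening of A6 must break a benzylic ether in the presence of three alkenes, which excludes hydrogenolysis and leaves dissolving-metal or hydride/Lewis-acid conditions that threaten the prenyl and dimethylallyl groups. A8 could also be intercepted by the electron-rich prenyl alkene of A9. Ring B with its dimethylchroman must still be made, so the alternative comes on top of step 9 and does not replace it.
- Comparison: mechanism and selectivity rules are those of the chosen key step (equal). From 15 the alternative needs a vinylation, the cycloaddition, the ring opening and the deprotection, against steps 17 and 18; this is roughly offset by the shorter ring A fragment, so step economy is about equal. The chosen plan needs no detour through a stereocentre and no reduction late in the synthesis.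

Key step: step 9

## Route

Step 1
Reactants: 1 2-bromo-5-hydroxy-4-methoxybenzaldehyde
Product: 2 2-bromo-4,5-dihydroxybenzaldehyde
Conditions: BBr3 (2.5 equiv), CH2Cl2, −78 → 0 °C; then H2O
Reagents that add atoms: none
Why: Lewis-acid cleavage of an aryl methyl ether by BBr3; the aldehyde and the aryl bromide are inert and the catechol is released when the aryl borate is hydrolysed.

Step 2
Reactants: 2 2-bromo-4,5-dihydroxybenzaldehyde
Product: 3 2-bromo-5-hydroxy-4-(methoxymethoxy)benzaldehyde
Conditions: MOMCl (1.05 equiv), K2CO3 (1.05 equiv), acetone, 0 °C → rt
Reagents that add atoms: chloromethyl methyl ether, COCCl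
Why: Williamson-type O-alkylation; the C4 hydroxyl para to the formyl group is far more acidic than the C5 hydroxyl, so one equivalent of weak base forms mainly that phenoxide and the acetal goes on the oxygen that becomes the chroman C8 oxygen.

Step 3
Reactants: 3 2-bromo-5-hydroxy-4-(methoxymethoxy)benzaldehyde
Product: 4 2-bromo-5-[(tert-butyldimethylsilyl)oxy]-4-(methoxymethoxy)benzaldehyde
Conditions: TBSCl, imidazole, CH2Cl2, rt
Reagents that add atoms: tert-butyldimethylsilyl chloride, CC(C)(C)[Si](C)(C)Cl
Why: standard silylation of the remaining phenol, which would otherwise quench the Grignard reagent and alkylate itself with the benzylic bromide; the silyl group cannot migrate because the neighbouring oxygen is an acetal.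

Step 4
Reactants: 4 2-bromo-5-[(tert-butyldimethylsilyl)oxy]-4-(methoxymethoxy)benzaldehyde
Product: 5 {2-bromo-5-[(tert-butyldimethylsilyl)oxy]-4-(methoxymethoxy)phenyl}methanol
Conditions: NaBH4, THF/MeOH (10:1), 0 °C
Reagents that add atoms: none
Why: chemoselective hydride reduction of the aldehyde; a short reaction at 0 °C should leave the aryl silyl ether, the acetal and the aryl bromide untouched.

Step 5
Reactants: 5 {2-bromo-5-[(tert-butyldimethylsilyl)oxy]-4-(methoxymethoxy)phenyl}methanol
Product: 6 [4-bromo-5-(bromomethyl)-2-(methoxymethoxy)phenoxy](tert-butyl)dimethylsilane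
Conditions: CBr4, PPh3, CH2Cl2, 0 °C
Reagents that add atoms: carbon tetrabromide, BrC(Br)(Br)Br
Why: Appel reaction of a benzylic alcohol; the neutral conditions should spare the acid-labile acetal and the silyl ether, and the reactive bromide is used crude.

Step 6
Reactants: 6 [4-bromo-5-(bromomethyl)-2-(methoxymethoxy)phenoxy](tert-butyl)dimethylsilane
Product: 8 4-bromo-2-(methoxymethoxy)-5-(prop-2-en-1-yl)phenol, via allylated silyl ether 7 (not isolated)
Conditions: CH2=CHMgBr (1.5 equiv), CuI (10 mol %), 2,2'-bipyridyl (10 mol %), THF, −20 → 0 °C; aq. NH4Cl; crude, then TBAF, THF, 0 °C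
Reagents that add atoms: vinylmagnesium bromide, C=C[Mg]Br
Why: copper-catalysed cross-coupling of a benzylic bromide with a vinyl Grignard reagent builds the allyl group while the aryl bromide, inert to organocopper species at this temperature, is kept; fluoride then cleaves the aryl silyl ether of the crude product to free the phenol needed for the formylation.

Step 7
Reactants: 8 4-bromo-2-(methoxymethoxy)-5-(prop-2-en-1-yl)phenol
Product: 9 6-allyl-5-bromo-2-hydroxy-3-(methoxymethoxy)benzaldehyde
Conditions: MgCl2 (2 equiv), Et3N (4 equiv), (CH2O)n (6 equiv), THF, reflux
Reagents that add atoms: paraformaldehyde (formaldehyde), C=O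
Why: Casnati–Skattebøl ortho-formylation: the magnesium phenoxide delivers formaldehyde to the only free ortho position and a second formaldehyde takes up hydride to give the aldehyde; the acetal, the allyl group and the aryl bromide are inert to these mildly basic conditions.

Step 8
Reactants: 9 6-allyl-5-bromo-2-hydroxy-3-(methoxymethoxy)benzaldehyde
Product: 10 3-allyl-4-bromo-2-(hydroxymethyl)-6-(methoxymethoxy)phenol
Conditions: NaBH4, THF/EtOH, 0 °C; pH 7 phosphate buffer work-up
Reagents that add atoms: none
Why: hydride reduction of the salicylaldehyde to the salicyl alcohol; a neutral work-up avoids premature acid-induced methide formation.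

Step 9
Reactants: 10 3-allyl-4-bromo-2-(hydroxymethyl)-6-(methoxymethoxy)phenol; 11 2-methylpropene
Product: 13 5-allyl-6-bromo-8-(methoxymethoxy)-2,2-dimethylchroman, via ortho-quinone methide 12 (not isolated)
Conditions: 11 (ca. 30 equiv, condensed), toluene (0.05 M), sealed steel autoclave, 170 °C
Reagents that add atoms: none
Why: On heating, the hydrogen-bonded 2-hydroxybenzyl alcohol 10 should lose water in a thermal 1,4-elimination to give the ortho-quinone methide 12, an electron-poor 1-oxadiene whose return to a benzene ring drives what follows. 12 should add 2-methylpropene in a concerted but asynchronous inverse-electron-demand hetero-Diels–Alder reaction; the closest known reaction type is the thermal chroman synthesis from 2-hydroxybenzyl alcohols and simple alkenes. The dihydropyran ring closes by intermolecular (4+2) cycloaddition, the methide carbon (future C4) bonding to the CH2 of the alkene (C3) and the carbonyl oxygen (O1) to the disubstituted carbon (C2). No stereocentre arises, because C2 carries two methyl groups and C3 and C4 are methylenes. The step needs regioselectivity, which the polarisation of 12 (electrophilic CH2) and the ability of the inner alkene carbon to carry positive charge secure, so that the 2,2- and not the 3,3-dimethyl isomer forms. It also needs chemoselectivity: only one CH2OH sits ortho to a free phenol, the C8 oxygen is an acetal so that 12 cannot tautomerise to an ortho-quinone, and the neighbouring allyl group can neither reach the oxadiene in a (4+2) geometry nor compete with the alkene used in large excess, whereas a prenyl group would close an indane by attack on the methide carbon. High dilution in the alkene should keep dimerisation of 12 down, and the neutral conditions make the hindered C2–O1 bond without a tertiary cation, so the aryl bromide, the acetal and the allyl group should survive.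

Step 10
Reactants: 13 5-allyl-6-bromo-8-(methoxymethoxy)-2,2-dimethylchroman; 14 2-methylbut-2-ene
Product: 15 6-bromo-8-(methoxymethoxy)-2,2-dimethyl-5-(3-methylbut-2-en-1-yl)chroman
Conditions: 14 (excess, cosolvent), second-generation Grubbs catalyst RuCl2(=CHPh)(PCy3)(H2IMes) (3 mol %), CH2Cl2, 40 °C, sealed tube
Reagents that add atoms: none
Why: olefin cross-metathesis of a terminal allylarene with a large excess of a trisubstituted alkene transfers the isopropylidene unit and releases propene; the trisubstituted product is not a metathesis substrate, so the reaction should stop at the prenyl group.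

Step 11
Reactants: 16 7-hydroxy-2H-chromen-2-one (umbelliferone)
Product: 17 7-hydroxychroman-2-one
Conditions: H2 (4 atm), Pd/C (10 wt %), AcOH, 50 °C
Reagents that add atoms: none
Why: catalytic hydrogenation of the conjugated C3–C4 double bond of a coumarin; it is placed here because no other alkene is present yet.

Step 12
Reactants: 17 7-hydroxychroman-2-one
Product: 18 7-[(3-methylbut-2-en-1-yl)oxy]chroman-2-one
Conditions: prenyl bromide (1.2 equiv), K2CO3 (1.5 equiv), acetone, rt → 45 °C
Reagents that add atoms: 1-bromo-3-methylbut-2-ene, CC(C)=CCBr
Why: Williamson etherification (SN2) at the only free phenol; the second ring A oxygen is masked in the lactone, so no regiochemical question arises.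

Step 13
Reactants: 18 7-[(3-methylbut-2-en-1-yl)oxy]chroman-2-one
Product: 20 6-(2-methylbut-3-en-2-yl)-2-oxochroman-7-yl acetate, via rearranged phenol 19 (not isolated)
Conditions: Ac2O (3 equiv), PhNEt2, 190 °C, sealed tube, Ar
Reagents that add atoms: acetic anhydride, CC(=O)OC(C)=O
Why: aromatic Claisen rearrangement ([3,3]-sigmatropic shift) of the aryl prenyl ether carries the dimethyl-substituted terminus to the ortho carbon and so creates the quaternary 1,1-dimethylallyl carbon; C6 should be preferred over C8, which lies between two oxygens. Acetic anhydride acylates the phenol as it forms, which blocks the further (abnormal Claisen) rearrangement and keeps the phenol from opening the lactone of another molecule.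

Step 14
Reactants: 20 6-(2-methylbut-3-en-2-yl)-2-oxochroman-7-yl acetate
Product: 21 4-(3-hydroxypropyl)-6-(2-methylbut-3-en-2-yl)benzene-1,3-diol
Conditions: LiAlH4 (3 equiv), THF, 0 °C → rt; aq. potassium sodium tartrate
Reagents that add atoms: none
Why: hydride reduction opens the lactone to the primary alcohol and the C2' phenol and removes the acetate in the same operation; the isolated terminal alkene is inert to LiAlH4 and the tartrate work-up avoids acid.

Step 15
Reactants: 21 4-(3-hydroxypropyl)-6-(2-methylbut-3-en-2-yl)benzene-1,3-diol
Product: 22 3-[2,4-bis(methoxymethoxy)-5-(2-methylbut-3-en-2-yl)phenyl]propan-1-ol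
Conditions: NaH (2.05 equiv), THF/DMF, 0 °C; MOMCl (2.1 equiv), 0 °C
Reagents that add atoms: chloromethyl methyl ether, COCCl
Why: phenoxide-selective Williamson alkylation; two equivalents of base deprotonate only the two phenols (pKa about 10 against about 16 for the primary alcohol), so the alcohol should stay free.

Step 16
Reactants: 22 3-[2,4-bis(methoxymethoxy)-5-(2-methylbut-3-en-2-yl)phenyl]propan-1-ol
Product: 23 1-(3-iodopropyl)-2,4-bis(methoxymethoxy)-5-(2-methylbut-3-en-2-yl)benzene
Conditions: I2, PPh3, imidazole, CH2Cl2, 0 °C → rt
Reagents that add atoms: iodine, II
Why: Appel-type iodination of the primary alcohol by SN2 displacement of the oxyphosphonium group; imidazole buffers the medium, so the acetals and the terminal alkene should be untouched.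

Step 17
Reactants: 23 1-(3-iodopropyl)-2,4-bis(methoxymethoxy)-5-(2-methylbut-3-en-2-yl)benzene; 15 6-bromo-8-(methoxymethoxy)-2,2-dimethyl-5-(3-methylbut-2-en-1-yl)chroman
Product: 25 6-{3-[2,4-bis(methoxymethoxy)-5-(2-methylbut-3-en-2-yl)phenyl]propyl}-8-(methoxymethoxy)-2,2-dimethyl-5-(3-methylbut-2-en-1-yl)chroman, via alkylzinc iodide 24 (not isolated)
Conditions: 23 (1.3 equiv), Zn dust (activated with BrCH2CH2Br and TMSCl), LiCl, THF, 40 °C; then 15, Pd(OAc)2 (2 mol %), SPhos (4 mol %), THF, 50 °C
Reagents that add atoms: none
Why: Negishi cross-coupling: LiCl-promoted zinc insertion into the primary iodide gives 24, which tolerates acetals and alkenes; oxidative addition of zerovalent palladium into the C6–Br bond of 15, transmetalation and reductive elimination form the sp3–sp2 bond, and the bulky electron-rich biarylphosphine should favour reductive elimination over β-hydride elimination.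

Step 18
Reactants: 25 6-{3-[2,4-bis(methoxymethoxy)-5-(2-methylbut-3-en-2-yl)phenyl]propyl}-8-(methoxymethoxy)-2,2-dimethyl-5-(3-methylbut-2-en-1-yl)chroman
Product: 26 kazinol D, 4-{3-[8-hydroxy-2,2-dimethyl-5-(3-methylbut-2-en-1-yl)chroman-6-yl]propyl}-6-(2-methylbut-3-en-2-yl)benzene-1,3-diol
Conditions: aq. HCl (3 M), MeOH/THF, 40 °C
Reagents that add atoms: none
Why: acid-catalysed methanolysis of the three aryl methoxymethyl acetals; under dilute acid at moderate temperature the prenyl group (no neighbouring hydroxyl) and the monosubstituted alkene of the dimethylallyl group (which would have to form a secondary cation) should react much more slowly than the acetals.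

## Compound list

1 | 2-bromo-5-hydroxy-4-methoxybenzaldehyde | COc1cc(Br)c(C=O)cc1O | starting material
2 | 2-bromo-4,5-dihydroxybenzaldehyde | O=Cc1cc(O)c(O)cc1Br | intermediate
3 | 2-bromo-5-hydroxy-4-(methoxymethoxy)benzaldehyde | COCOc1cc(Br)c(C=O)cc1O | intermediate
4 | 2-bromo-5-[(tert-butyldimethylsilyl)oxy]-4-(methoxymethoxy)benzaldehyde | COCOc1cc(Br)c(C=O)cc1O[Si](C)(C)C(C)(C)C | intermediate
5 | {2-bromo-5-[(tert-butyldimethylsilyl)oxy]-4-(methoxymethoxy)phenyl}methanol | COCOc1cc(Br)c(CO)cc1O[Si](C)(C)C(C)(C)C | intermediate
6 | [4-bromo-5-(bromomethyl)-2-(methoxymethoxy)phenoxy](tert-butyl)dimethylsilane | COCOc1cc(Br)c(CBr)cc1O[Si](C)(C)C(C)(C)C | intermediate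
7 | [4-bromo-2-(methoxymethoxy)-5-(prop-2-en-1-yl)phenoxy](tert-butyl)dimethylsilane | C=CCc1cc(O[Si](C)(C)C(C)(C)C)c(OCOC)cc1Br | intermediate (not isolated)
8 | 4-bromo-2-(methoxymethoxy)-5-(prop-2-en-1-yl)phenol | C=CCc1cc(O)c(OCOC)cc1Br | intermediate
9 | 6-allyl-5-bromo-2-hydroxy-3-(methoxymethoxy)benzaldehyde | C=CCc1c(Br)cc(OCOC)c(O)c1C=O | intermediate
10 | 3-allyl-4-bromo-2-(hydroxymethyl)-6-(methoxymethoxy)phenol | C=CCc1c(Br)cc(OCOC)c(O)c1CO | intermediate
11 | 2-methylpropene | C=C(C)C | starting material
12 | 5-allyl-4-bromo-2-(methoxymethoxy)-6-methylidenecyclohexa-2,4-dien-1-one | C=CCC1=C(Br)C=C(OCOC)C(=O)C1=C | intermediate (not isolated)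
13 | 5-allyl-6-bromo-8-(methoxymethoxy)-2,2-dimethylchroman | C=CCc1c(Br)cc(OCOC)c2c1CCC(C)(C)O2 | intermediate
14 | 2-methylbut-2-ene | CC=C(C)C | starting material
15 | 6-bromo-8-(methoxymethoxy)-2,2-dimethyl-5-(3-methylbut-2-en-1-yl)chroman | CC(C)=CCc1c(Br)cc(OCOC)c2c1CCC(C)(C)O2 | intermediate
16 | 7-hydroxy-2H-chromen-2-one (umbelliferone) | O=c1ccc2ccc(O)cc2o1 | starting material
17 | 7-hydroxychroman-2-one | O=C1CCc2ccc(O)cc2O1 | intermediate
18 | 7-[(3-methylbut-2-en-1-yl)oxy]chroman-2-one | CC(C)=CCOc1ccc2CCC(=O)Oc2c1 | intermediate
19 | 7-hydroxy-6-(2-methylbut-3-en-2-yl)chroman-2-one | C=CC(C)(C)c1cc2CCC(=O)Oc2cc1O | intermediate (not isolated)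
20 | 6-(2-methylbut-3-en-2-yl)-2-oxochroman-7-yl acetate | C=CC(C)(C)c1cc2CCC(=O)Oc2cc1OC(C)=O | intermediate
21 | 4-(3-hydroxypropyl)-6-(2-methylbut-3-en-2-yl)benzene-1,3-diol | C=CC(C)(C)c1cc(CCCO)c(O)cc1O | intermediate
22 | 3-[2,4-bis(methoxymethoxy)-5-(2-methylbut-3-en-2-yl)phenyl]propan-1-ol | C=CC(C)(C)c1cc(CCCO)c(OCOC)cc1OCOC | intermediate
23 | 1-(3-iodopropyl)-2,4-bis(methoxymethoxy)-5-(2-methylbut-3-en-2-yl)benzene | C=CC(C)(C)c1cc(CCCI)c(OCOC)cc1OCOC | intermediate
24 | {3-[2,4-bis(methoxymethoxy)-5-(2-methylbut-3-en-2-yl)phenyl]propyl}zinc iodide | C=CC(C)(C)c1cc(CCC[Zn]I)c(OCOC)cc1OCOC | intermediate (not isolated)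
25 | 6-{3-[2,4-bis(methoxymethoxy)-5-(2-methylbut-3-en-2-yl)phenyl]propyl}-8-(methoxymethoxy)-2,2-dimethyl-5-(3-methylbut-2-en-1-yl)chroman | C=CC(C)(C)c1cc(CCCc2cc(OCOC)c3c(c2CC=C(C)C)CCC(C)(C)O3)c(OCOC)cc1OCOC | intermediate
26 | kazinol D, 4-{3-[8-hydroxy-2,2-dimethyl-5-(3-methylbut-2-en-1-yl)chroman-6-yl]propyl}-6-(2-methylbut-3-en-2-yl)benzene-1,3-diol | C=CC(C)(C)c1cc(CCCc2cc(O)c3c(c2CC=C(C)C)CCC(C)(C)O3)c(O)cc1O | target

## Step count and least certain steps

Total: 18 steps. Longest linear sequence: 12 steps (steps 1 to 10, 17 and 18, from 1). The ring A branch has 6 steps (11 to 16) before the two halves meet in step 17.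

**Step 9 (key step).** The dehydration may be slow at temperatures the acetal tolerates, and the methide may condense with itself or with unchanged 10 faster than it captures an unactivated alkene. The acetal may also be lost to the water set free at 170 °C. The fallback replaces the thermal cycloaddition by a low-temperature anionic sequence. It sets out from 10, which is acylated at the phenol oxygen (Boc2O, iPr2NEt, trace DMAP, CH2Cl2, −20 °C, conditions under which the phenol reacts before the primary alcohol) to give tert-butyl [3-allyl-4-bromo-2-(hydroxymethyl)-6-(methoxymethoxy)phenyl] carbonate F1. Treatment of F1 with methallylmagnesium chloride (2.5 equiv, THF, −78 °C → rt) should deprotonate the benzylic alcohol, move the carbonate to that oxygen and expel tert-butyl carbonate, so that 12 forms at low temperature and takes up a second equivalent of the Grignard reagent in a 1,4-addition. This gives 3-allyl-4-bromo-6-(methoxymethoxy)-2-(3-methylbut-3-en-1-yl)phenol F2. Markovnikov hydroalkoxylation of the 1,1-disubstituted alkene of F2 (catalytic camphorsulfonic acid, dry CH2Cl2, 0 °C → rt; the allyl group would need a secondary cation and should not react) closes the ring, and the route is rejoined at 13.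

**Step 13.** The shift may go in part to C8, since the lactone oxygen is only a weak director, and the prenyl ether may be lost by ionisation at 190 °C. The fallback changes the substrate of the rearrangement to an open-chain one with a bulky donor beside the unwanted position. It sets out from 18: NaOMe in MeOH opens the lactone to methyl 3-{2-hydroxy-4-[(3-methylbut-2-en-1-yl)oxy]phenyl}propanoate F3 (as its sodium phenoxide). After removal of the methanol this is alkylated with MOMCl in DMF to give methyl 3-{2-(methoxymethoxy)-4-[(3-methylbut-2-en-1-yl)oxy]phenyl}propanoate F4. Heating F4 in PhNEt2 at 190 °C should now send the prenyl terminus away from the acetal-flanked position and give methyl 3-[4-hydroxy-2-(methoxymethoxy)-5-(2-methylbut-3-en-2-yl)phenyl]propanoate F5. NaH and MOMCl convert F5 to methyl 3-[2,4-bis(methoxymethoxy)-5-(2-methylbut-3-en-2-yl)phenyl]propanoate F6, and LiAlH4 reduction of F6 rejoins the route at 22.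

**Step 17.** Zinc insertion may be incomplete or accompanied by homocoupling. Oxidative addition into the hindered, electron-rich bromide may be so slow that protodezincation and β-hydride elimination from the alkylpalladium species take over. The fallback reverses the polarity and needs no palladium. It sets out from 15, which on bromine–lithium exchange (t-BuLi, 2.1 equiv, THF, −78 °C) should give [8-(methoxymethoxy)-2,2-dimethyl-5-(3-methylbut-2-en-1-yl)chroman-6-yl]lithium F7. SN2 alkylation of F7 with the primary iodide 23 (THF/DMPU, −78 → −20 °C) rejoins the route at 25.

**Step 18.** Acid may close the 1,1-dimethylallyl group onto the neighbouring C4' hydroxyl or add methanol to the prenyl group before the hindered acetal beside the quaternary carbon is gone. The fallback replaces protic hydrolysis by silyl exchange through a discrete intermediate. It sets out from 25: TMSOTf and 2,2'-bipyridyl (CH2Cl2, 0 °C → rt) should convert the three aryl acetals into the tris(trimethylsilyl) ether F8, 6-{3-[5-(2-methylbut-3-en-2-yl)-2,4-bis(trimethylsilyloxy)phenyl]propyl}-2,2-dimethyl-5-(3-methylbut-2-en-1-yl)-8-(trimethylsilyloxy)chroman. Hydrolysis of F8 with water at neutral pH rejoins the route at 26.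

**Step 7.** Chelation of magnesium by the ortho acetal and deactivation by the para bromine may make the formylation sluggish, and long heating may lead on to methoxymethylation of the ring. The fallback installs the CH2OH carbon directly at the alcohol level. It sets out from 8, which with PhB(OH)2, paraformaldehyde and catalytic propionic acid in refluxing toluene (Dean–Stark trap) should give the boron-templated ortho-hydroxymethylation product, 5-allyl-6-bromo-8-(methoxymethoxy)-2-phenyl-4H-1,3,2-benzodioxaborinine F9. Transesterification of F9 with propane-1,3-diol rejoins the route at 10, passing over 9.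

## Further compounds

F1 | step 9 | tert-butyl [3-allyl-4-bromo-2-(hydroxymethyl)-6-(methoxymethoxy)phenyl] carbonate | C=CCc1c(Br)cc(OCOC)c(OC(=O)OC(C)(C)C)c1CO
F2 | step 9 | 3-allyl-4-bromo-6-(methoxymethoxy)-2-(3-methylbut-3-en-1-yl)phenol | C=CCc1c(Br)cc(OCOC)c(O)c1CCC(C)=C
F3 | step 13 | methyl 3-{2-hydroxy-4-[(3-methylbut-2-en-1-yl)oxy]phenyl}propanoate | COC(=O)CCc1ccc(OCC=C(C)C)cc1O
F4 | step 13 | methyl 3-{2-(methoxymethoxy)-4-[(3-methylbut-2-en-1-yl)oxy]phenyl}propanoate | COC(=O)CCc1ccc(OCC=C(C)C)cc1OCOC
F5 | step 13 | methyl 3-[4-hydroxy-2-(methoxymethoxy)-5-(2-methylbut-3-en-2-yl)phenyl]propanoate | C=CC(C)(C)c1cc(CCC(=O)OC)c(OCOC)cc1O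
F6 | step 13 | methyl 3-[2,4-bis(methoxymethoxy)-5-(2-methylbut-3-en-2-yl)phenyl]propanoate | C=CC(C)(C)c1cc(CCC(=O)OC)c(OCOC)cc1OCOC
F7 | step 17 | [8-(methoxymethoxy)-2,2-dimethyl-5-(3-methylbut-2-en-1-yl)chroman-6-yl]lithium | [Li]c1cc(OCOC)c2c(c1CC=C(C)C)CCC(C)(C)O2
F8 | step 18 | 6-{3-[5-(2-methylbut-3-en-2-yl)-2,4-bis(trimethylsilyloxy)phenyl]propyl}-2,2-dimethyl-5-(3-methylbut-2-en-1-yl)-8-(trimethylsilyloxy)chroman | C=CC(C)(C)c1cc(CCCc2cc(O[Si](C)(C)C)c3c(c2CC=C(C)C)CCC(C)(C)O3)c(O[Si](C)(C)C)cc1O[Si](C)(C)C
F9 | step 7 | 5-allyl-6-bromo-8-(methoxymethoxy)-2-phenyl-4H-1,3,2-benzodioxaborinine | C=CCc1c(Br)cc(OCOC)c2OB(c3ccccc3)OCc12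
A1 | alternative 1 | 5-(methoxymethoxy)-4-{3-[8-(methoxymethoxy)-2,2-dimethyl-5-(3-methylbut-2-en-1-yl)chroman-6-yl]propyl}-2-(2-methylbut-3-en-2-yl)phenol | C=CC(C)(C)c1cc(CCCc2cc(OCOC)c3c(c2CC=C(C)C)CCC(C)(C)O3)c(OCOC)cc1O
A2 | alternative 1 | tert-butyl {2-acetyl-5-(methoxymethoxy)-4-[3-(8-(methoxymethoxy)-2,2-dimethyl-5-(3-methylbut-2-en-1-yl)chroman-6-yl)propyl]phenyl} carbonate | CC(=O)c1cc(CCCc2cc(OCOC)c3c(c2CC=C(C)C)CCC(C)(C)O3)c(OCOC)cc1OC(=O)OC(C)(C)C
A3 | alternative 1 | 3-(methoxymethoxy)-4-{3-[8-(methoxymethoxy)-2,2-dimethyl-5-(3-methylbut-2-en-1-yl)chroman-6-yl]propyl}-6-(propan-2-ylidene)cyclohexa-2,4-dien-1-one | CC(C)=C1C=C(CCCc2cc(OCOC)c3c(c2CC=C(C)C)CCC(C)(C)O3)C(OCOC)=CC1=O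
A4 | alternative 2 | 6-{3-[2,4-bis(tert-butyldimethylsilyloxy)-5-(2-methylbut-3-en-2-yl)phenyl]propyl}-2,2-dimethyl-5-(3-methylbut-2-en-1-yl)-8-[2-(trimethylsilyl)ethoxy]chroman | C=CC(C)(C)c1cc(CCCc2cc(OCC[Si](C)(C)C)c3c(c2CC=C(C)C)CCC(C)(C)O3)c(O[Si](C)(C)C(C)(C)C)cc1O[Si](C)(C)C(C)(C)C
A5 | alternative 2 | 6-{3-[2,4-bis(tert-butyldimethylsilyloxy)-5-(2-methylbut-3-en-2-yl)phenyl]propyl}-3-[(2,9-dimethyldec-8-en-5-yn-2-yl)oxy]-4-[2-(trimethylsilyl)ethoxy]pyridazine | C=CC(C)(C)c1cc(CCCc2cc(OCC[Si](C)(C)C)c(OC(C)(C)CCC#CCC=C(C)C)nn2)c(O[Si](C)(C)C(C)(C)C)cc1O[Si](C)(C)C(C)(C)C
A6 | alternative 3 | racemic 7-(methoxymethoxy)-6-(2-methylbut-3-en-2-yl)-2-[8-(methoxymethoxy)-2,2-dimethyl-5-(3-methylbut-2-en-1-yl)chroman-6-yl]chroman | C=CC(C)(C)c1cc2c(cc1OCOC)OC(CC2)c1cc(OCOC)c2c(c1CC=C(C)C)CCC(C)(C)O2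
A7 | alternative 3 | 2-(hydroxymethyl)-5-(methoxymethoxy)-4-(2-methylbut-3-en-2-yl)phenol | C=CC(C)(C)c1cc(CO)c(O)cc1OCOC
A8 | alternative 3 | 3-(methoxymethoxy)-4-(2-methylbut-3-en-2-yl)-6-methylidenecyclohexa-2,4-dien-1-one | C=C1C=C(C(C)(C)C=C)C(OCOC)=CC1=O
A9 | alternative 3 | 8-(methoxymethoxy)-2,2-dimethyl-5-(3-methylbut-2-en-1-yl)-6-vinylchroman | C=Cc1cc(OCOC)c2c(c1CC=C(C)C)CCC(C)(C)O2
A10 | alternative 3 | 5-(methoxymethoxy)-2-{3-[8-(methoxymethoxy)-2,2-dimethyl-5-(3-methylbut-2-en-1-yl)chroman-6-yl]propyl}-4-(2-methylbut-3-en-2-yl)phenol | C=CC(C)(C)c1cc(CCCc2cc(OCOC)c3c(c2CC=C(C)C)CCC(C)(C)O3)c(O)cc1OCOC
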